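Numbering used throughout: ring carbons C1–C10 (C10 carries the ester carbon C14, C4 carries C15 = CH2OH), lactone O6–C12(=O)–C11(=C13H2)–C7, isobutyrate on O8, acetate on O9.
Retrosynthetic cuts: C11–C12 (γ-lactone, last C–C bond), C1=C10 (ten-membered ring, ring-closing metathesis), C6–C7 (allenylzinc plus enal), C7–C11 and C9–C10 (two alkyne-derived units), C8–C9 (alkoxyallylboration), C3–C4 (Negishi coupling).
Forward order: a C7–C10 propargylic mesylate and a C1–C6 dienal are joined at C6–C7, the carbocycle is closed at C1=C10, the lactone is closed last on the intact macrocycle, then the C8 acetal is exchanged for isobutyrate and C15–OH is unmasked.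
Enabling feature: O6 on C6 and an ethynyl group on the adjacent C7 (a homopropargylic oxygen), so that a carbonyl carbon carried by O6 reaches the inner alkyne carbon C11 in a 5-exo-dig closure that forms ring O6–C12–C11–C7–C6 and leaves C13 as the exocyclic methylene.
Stereochemistry: C8 and C9 from a reagent-controlled (isopinocampheyl) syn-alkoxyallylboration, the C7 carbinol from Felkin–Anh addition, C6 and C7 of the target from the stereospecific, anti-selective allenylzinc addition (net inversion at C7), C4=C5 from trans-hydroalumination/iodination and a stereoretentive coupling, C1=C10 from ring constraint.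

Key step: step 16

Step 1
Reactants: 1 prop-2-en-1-ol
Product: 2 3-(methoxymethoxy)prop-1-ene
Conditions: MOMCl, iPr2NEt, CH2Cl2, 0 °C to rt
Reagents that add atoms: chloromethyl methyl ether, COCCl
Why: O-alkylation of the alcohol by the α-chloro ether (methoxymethyl acetal formation) should give the allyl ether needed for γ-alkoxyallyl metalation, and no stereocentre is formed.

Step 2
Reactants: 2 3-(methoxymethoxy)prop-1-ene; 3 3-(trimethylsilyl)prop-2-ynal
Product: 6 (3S,4S)-3-(methoxymethoxy)hex-1-en-5-yn-4-ol, via allylborane 4 (not isolated), via C-silyl enynol 5 (not isolated)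
Conditions: sec-BuLi, THF, −78 °C; (+)-Ipc2BOMe; BF3·OEt2; 3, −78 °C; NaOH, H2O2; then K2CO3, MeOH, rt
Reagents that add atoms: none
Why: Brown asymmetric alkoxyallylboration: the (Z)-γ-(methoxymethoxy)allylborane 4 should add through a closed chair transition state, so that the Z geometry fixes the syn relation of O8 and O9 and the isopinocampheyl groups derived from (−)-α-pinene direct the allyl unit to the Re face of the ynal (C8 and C9 both S), after which basic methanol cleaves the alkynyl C–Si bond of 5.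

Step 3
Reactants: 6 (3S,4S)-3-(methoxymethoxy)hex-1-en-5-yn-4-ol
Product: 7 methyl (3S,4S)-3-hydroxy-4-(methoxymethoxy)-2-methylidenehex-5-enoate
Conditions: Pd(OAc)2 (cat.), 2-(diphenylphosphino)pyridine, CH3SO3H (cat.), CO, MeOH, 45 °C
Reagents that add atoms: carbon monoxide, [C-]#[O+]; methanol, CO
Why: Palladium-catalysed Markovnikov hydromethoxycarbonylation of a terminal alkyne: with the pyridylphosphine ligand the divalent palladium hydride should place the ester group on the inner alkyne carbon C10, giving the 2-substituted acrylate while the monosubstituted alkene and both stereocentres stay untouched.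

Step 4
Reactants: 7 methyl (3S,4S)-3-hydroxy-4-(methoxymethoxy)-2-methylidenehex-5-enoate
Product: 8 methyl (3S,4S)-3-(acetyloxy)-4-(methoxymethoxy)-2-methylidenehex-5-enoate
Conditions: Ac2O, pyridine, DMAP (cat.), CH2Cl2, 0 °C
Reagents that add atoms: acetic anhydride, CC(=O)OC(C)=O
Why: Nucleophile-catalysed acylation of the only free hydroxyl puts the acetate on O9 at the moment this oxygen is the single unprotected one, with retention at C9.

Step 5
Reactants: 8 methyl (3S,4S)-3-(acetyloxy)-4-(methoxymethoxy)-2-methylidenehex-5-enoate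
Product: 9 methyl (3S,4R)-3-(acetyloxy)-4-(methoxymethoxy)-2-methylidene-5-oxopentanoate
Conditions: O3, pyridine, CH2Cl2, −78 °C
Reagents that add atoms: ozone, [O-][O+]=O
Why: Chemoselective ozonolysis: the electron-rich monosubstituted vinyl group should react far faster with the electrophilic oxidant than the electron-poor acrylate, and pyridine decomposes the carbonyl oxide directly to the C7 aldehyde (the descriptor at C8 changes only because the substituent ranking changes).

Step 6
Reactants: 9 methyl (3S,4R)-3-(acetyloxy)-4-(methoxymethoxy)-2-methylidene-5-oxopentanoate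
Product: 10 methyl (3S,4S,5S)-3-(acetyloxy)-5-hydroxy-4-(methoxymethoxy)-2-methylidene-7-(trimethylsilyl)hept-6-ynoate
Conditions: Me3SiC≡CH, n-BuLi, THF, −78 °C; ClTi(OiPr)3; then 9, −78 to −40 °C
Reagents that add atoms: ethynyltrimethylsilane, C#C[Si](C)(C)C
Why: Felkin–Anh-controlled 1,2-addition of a non-chelating alkynyltitanium reagent: attack anti to the α-methoxymethoxy group should set the C7 carbinol anti to O8, and the titanium acetylide is mild enough to spare the acetate, the acrylate and the methyl ester.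

Step 7
Reactants: 10 methyl (3S,4S,5S)-3-(acetyloxy)-5-hydroxy-4-(methoxymethoxy)-2-methylidene-7-(trimethylsilyl)hept-6-ynoate
Product: 11 methyl (3S,4R,5S)-3-(acetyloxy)-5-[(methanesulfonyl)oxy]-4-(methoxymethoxy)-2-methylidene-7-(trimethylsilyl)hept-6-ynoate
Conditions: MsCl, Et3N, CH2Cl2, −78 °C
Reagents that add atoms: methanesulfonyl chloride, CS(=O)(=O)Cl
Why: Sulfonylation of the propargylic alcohol proceeds with retention at C7 and gives the leaving group for the allenylmetal formation, the mesylate being used without storage.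

Step 8
Reactants: 12 but-2-yne-1,4-diol
Product: 13 4-[(tert-butyldiphenylsilyl)oxy]but-2-yn-1-ol
Conditions: NaH (1 equiv), THF, 0 °C; TBDPSCl
Reagents that add atoms: tert-butyl(chloro)diphenylsilane, CC(C)(C)[Si](Cl)(c1ccccc1)c1ccccc1
Why: Monosilylation of a symmetrical diol through its monosodium alkoxide should give the mono-ether that carries the later C15 oxygen in protected form, and no stereocentre is formed.

Step 9
Reactants: 13 4-[(tert-butyldiphenylsilyl)oxy]but-2-yn-1-ol
Product: 15 (2Z)-4-[(tert-butyldiphenylsilyl)oxy]-3-iodobut-2-en-1-ol, via alkenylalanate 14 (not isolated)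
Conditions: NaAlH2(OCH2CH2OMe)2, THF, 0 °C; then I2, −78 °C
Reagents that add atoms: iodine, II
Why: Hydroxyl-directed trans-hydroalumination of the propargylic alcohol followed by iodinolysis of the C–Al bond with retention should give the Z iodoalkene, with iodine on the carbon remote from the free hydroxyl (C4) and cis to C6.

Step 10
Reactants: 15 (2Z)-4-[(tert-butyldiphenylsilyl)oxy]-3-iodobut-2-en-1-ol
Product: 16 (2E)-3-{[(tert-butyldiphenylsilyl)oxy]methyl}hepta-2,6-dien-1-ol
Conditions: CH2=CHCH2CH2ZnBr, Pd(dppf)Cl2 (cat.), THF, 40 °C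
Reagents that add atoms: but-3-en-1-ylzinc bromide, C=CCC[Zn]Br
Why: Negishi sp2–sp3 cross-coupling proceeds with retention of the alkene geometry, so the butenyl chain (C1–C3) ends cis to C6 as the C4=C5 bond of the target requires.

Step 11
Reactants: 16 (2E)-3-{[(tert-butyldiphenylsilyl)oxy]methyl}hepta-2,6-dien-1-ol
Product: 17 (2E)-3-{[(tert-butyldiphenylsilyl)oxy]methyl}hepta-2,6-dienal
Conditions: MnO2, CH2Cl2, rt
Reagents that add atoms: none
Why: Chemoselective oxidation of the allylic alcohol by MnO2 should give the enal without touching the silyl ether, the terminal alkene or the alkene geometry.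

Step 12
Reactants: 11 methyl (3S,4R,5S)-3-(acetyloxy)-5-[(methanesulfonyl)oxy]-4-(methoxymethoxy)-2-methylidene-7-(trimethylsilyl)hept-6-ynoate; 17 (2E)-3-{[(tert-butyldiphenylsilyl)oxy]methyl}hepta-2,6-dienal
Product: 19 methyl (3S,4S,5S,6R,7E)-3-(acetyloxy)-8-{[(tert-butyldiphenylsilyl)oxy]methyl}-6-hydroxy-4-(methoxymethoxy)-2-methylidene-5-[(trimethylsilyl)ethynyl]dodeca-7,11-dienoate, via allenylzinc 18 (not isolated)
Conditions: Pd(OAc)2 (cat.), PPh3 (cat.), Et2Zn, THF, −78 to −20 °C
Reagents that add atoms: none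
Why: Marshall propargylation (palladium-catalysed umpolung of a propargylic mesylate): zerovalent palladium should displace the mesylate anti in an SN2′ sense, transmetalation to zinc gives allenylzinc 18, and its closed SE2′ addition to the enal forms C6–C7 with net inversion at C7 and the anti adduct (hydroxyl versus C8 branch), which sets C6 (R) and C7 (S).

Step 13
Reactants: 19 methyl (3S,4S,5S,6R,7E)-3-(acetyloxy)-8-{[(tert-butyldiphenylsilyl)oxy]methyl}-6-hydroxy-4-(methoxymethoxy)-2-methylidene-5-[(trimethylsilyl)ethynyl]dodeca-7,11-dienoate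
Product: 20 methyl (1E,5E,7R,8S,9S,10S)-10-(acetyloxy)-5-{[(tert-butyldiphenylsilyl)oxy]methyl}-7-hydroxy-9-(methoxymethoxy)-8-[(trimethylsilyl)ethynyl]cyclodeca-1,5-diene-1-carboxylate
Conditions: second-generation Hoveyda–Grubbs catalyst (cat.), toluene (high dilution), 80 °C
Reagents that add atoms: none
Why: Ring-closing metathesis: the ruthenium alkylidene should load on the monosubstituted C1 alkene and close onto the tethered 1,1-disubstituted acrylate with loss of ethene, and the new C1=C10 bond should form with C2 cis to C9 (E by the sequence rule) because that is the low-strain arrangement in a cyclodeca-1,5-diene that already holds the cis C4=C5 bond, while the silyl alkyne and the trisubstituted alkene stay out of the reaction.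

Step 14
Reactants: 20 methyl (1E,5E,7R,8S,9S,10S)-10-(acetyloxy)-5-{[(tert-butyldiphenylsilyl)oxy]methyl}-7-hydroxy-9-(methoxymethoxy)-8-[(trimethylsilyl)ethynyl]cyclodeca-1,5-diene-1-carboxylate
Product: 21 methyl (1E,5E,7R,8S,9S,10S)-10-(acetyloxy)-5-{[(tert-butyldiphenylsilyl)oxy]methyl}-8-ethynyl-7-hydroxy-9-(methoxymethoxy)cyclodeca-1,5-diene-1-carboxylate
Conditions: AgNO3 (cat.), acetone/H2O, rt
Reagents that add atoms: none
Why: Silver-catalysed protodesilylation: AgNO3 should form the silver acetylide selectively from the alkynylsilane and water releases the terminal alkyne, while the acetate, the acetal and the silyl ether survive the neutral conditions.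

Step 15
Reactants: 21 methyl (1E,5E,7R,8S,9S,10S)-10-(acetyloxy)-5-{[(tert-butyldiphenylsilyl)oxy]methyl}-8-ethynyl-7-hydroxy-9-(methoxymethoxy)cyclodeca-1,5-diene-1-carboxylate
Product: 22 methyl (1E,5E,7R,8S,9S,10S)-10-(acetyloxy)-5-{[(tert-butyldiphenylsilyl)oxy]methyl}-8-ethynyl-9-(methoxymethoxy)-7-{[(phenylselanyl)carbonyl]oxy}cyclodeca-1,5-diene-1-carboxylate
Conditions: PhSeC(O)Cl (freshly prepared), pyridine, CH2Cl2, 0 °C
Reagents that add atoms: Se-phenyl carbonochloridoselenoate, O=C(Cl)[Se]c1ccccc1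
Why: O-acylation of the only free hydroxyl (O6) by the selenocarbonyl chloride installs the radical precursor with C12 already bound to O6, without passing through a labile allylic chloroformate.

Step 16
Reactants: 22 methyl (1E,5E,7R,8S,9S,10S)-10-(acetyloxy)-5-{[(tert-butyldiphenylsilyl)oxy]methyl}-8-ethynyl-9-(methoxymethoxy)-7-{[(phenylselanyl)carbonyl]oxy}cyclodeca-1,5-diene-1-carboxylate
Product: 23 methyl (3aS,4S,5S,6E,10E,11aR)-5-(acetyloxy)-10-{[(tert-butyldiphenylsilyl)oxy]methyl}-4-(methoxymethoxy)-3-methylidene-2-oxo-2,3,3a,4,5,8,9,11a-octahydrocyclodeca[b]furan-6-carboxylate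
Conditions: Bu3SnH (slow addition), Et3B, air, benzene, rt
Reagents that add atoms: none
Why: Et3B/O2 starts a tin hydride chain in which Bu3Sn• abstracts the phenylselanyl group from the selenocarbonate to give the alkoxycarbonyl radical on O6, whose carbonyl carbon C12 adds to the inner alkyne carbon C11, and the resulting σ-vinyl radical at C13 takes hydrogen from Bu3SnH. The closest known reaction type is the alkoxycarbonyl radical cyclisation of Se-phenyl selenocarbonates of homopropargylic alcohols to α-methylene-γ-butyrolactones. The γ-lactone ring (O6–C12–C11–C7–C6) is closed in the 5-exo-dig mode by the new C11–C12 bond, and the ten-membered ring is not touched. No stereocentre is created: C11 and C13 end as sp2 carbons, and the trans ring fusion follows from the configurations C6 (R) and C7 (S) set in step 12, which hold O6 and the ethynyl group gauche on adjacent carbons. The step needs cyclisation to outrun loss of CO2 from the allylic alkoxycarbonyl radical, direct reduction to the formate and stannyl radical addition to the alkyne; initiation at room temperature instead of at reflux, a low stationary tin hydride concentration and the fast selenium transfer are expected to secure this. The conjugated enoate, the acetate, the acetal and the silyl ether should be inert to the chain carriers, so the electrophilic α-methylene lactone appears only at this late point.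

Step 17
Reactants: 23 methyl (3aS,4S,5S,6E,10E,11aR)-5-(acetyloxy)-10-{[(tert-butyldiphenylsilyl)oxy]methyl}-4-(methoxymethoxy)-3-methylidene-2-oxo-2,3,3a,4,5,8,9,11a-octahydrocyclodeca[b]furan-6-carboxylate
Product: 24 methyl (3aR,4S,5S,6E,10E,11aR)-5-(acetyloxy)-10-{[(tert-butyldiphenylsilyl)oxy]methyl}-4-hydroxy-3-methylidene-2-oxo-2,3,3a,4,5,8,9,11a-octahydrocyclodeca[b]furan-6-carboxylate
Conditions: Me2BBr, CH2Cl2, −78 °C; then aq. NaHCO3
Reagents that add atoms: none
Why: Lewis acid cleavage of the methoxymethyl acetal: Me2BBr should convert the acetal into a bromomethyl ether that hydrolyses on bicarbonate work-up, freeing O8 at −78 °C while the silyl ether, the esters and the lactone stay intact (the 3a descriptor changes only through the substituent ranking).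

Step 18
Reactants: 24 methyl (3aR,4S,5S,6E,10E,11aR)-5-(acetyloxy)-10-{[(tert-butyldiphenylsilyl)oxy]methyl}-4-hydroxy-3-methylidene-2-oxo-2,3,3a,4,5,8,9,11a-octahydrocyclodeca[b]furan-6-carboxylate
Product: 25 methyl (3aS,4S,5S,6E,10E,11aR)-5-(acetyloxy)-10-{[(tert-butyldiphenylsilyl)oxy]methyl}-3-methylidene-4-[(2-methylpropanoyl)oxy]-2-oxo-2,3,3a,4,5,8,9,11a-octahydrocyclodeca[b]furan-6-carboxylate
Conditions: (CH3)2CHCOCl, pyridine, DMAP (cat.), CH2Cl2, 0 °C
Reagents that add atoms: 2-methylpropanoyl chloride, CC(C)C(=O)Cl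
Why: Nucleophile-catalysed acylation of the single free hydroxyl (O8) with the acid chloride, run directly on freshly prepared 24, should outrun 1,2-migration of the neighbouring acetate and places the isobutyrate on C8 with retention.

Step 19
Reactants: 25 methyl (3aS,4S,5S,6E,10E,11aR)-5-(acetyloxy)-10-{[(tert-butyldiphenylsilyl)oxy]methyl}-3-methylidene-4-[(2-methylpropanoyl)oxy]-2-oxo-2,3,3a,4,5,8,9,11a-octahydrocyclodeca[b]furan-6-carboxylate
Product: 26 methyl (3aS,4S,5S,6E,10E,11aR)-5-(acetyloxy)-10-(hydroxymethyl)-3-methylidene-4-[(2-methylpropanoyl)oxy]-2-oxo-2,3,3a,4,5,8,9,11a-octahydrocyclodeca[b]furan-6-carboxylate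
Conditions: HF·pyridine, THF, 0 °C to rt
Reagents that add atoms: none
Why: Fluoride-mediated cleavage of the Si–O bond by buffered HF should free the primary allylic alcohol C15–OH under conditions that neither add to the α-methylene lactone nor move the acyl groups.

Compound list
1 | prop-2-en-1-ol | C=CCO | starting material
2 | 3-(methoxymethoxy)prop-1-ene | C=CCOCOC | intermediate
3 | 3-(trimethylsilyl)prop-2-ynal | C[Si](C)(C)C#CC=O | starting material
4 | [(2Z)-3-(methoxymethoxy)prop-2-en-1-yl]bis[(1S,2R,3S,5S)-2,6,6-trimethylbicyclo[3.1.1]heptan-3-yl]borane | COCO/C=C\CB([C@H]1C[C@H]2C[C@@H]([C@@H]1C)C2(C)C)[C@H]1C[C@H]2C[C@@H]([C@@H]1C)C2(C)C | intermediate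
5 | (3S,4S)-3-(methoxymethoxy)-6-(trimethylsilyl)hex-1-en-5-yn-4-ol | C=C[C@H](OCOC)[C@@H](O)C#C[Si](C)(C)C | intermediate
6 | (3S,4S)-3-(methoxymethoxy)hex-1-en-5-yn-4-ol | C=C[C@H](OCOC)[C@@H](O)C#C | intermediate
7 | methyl (3S,4S)-3-hydroxy-4-(methoxymethoxy)-2-methylidenehex-5-enoate | C=C[C@H](OCOC)[C@@H](O)C(=C)C(=O)OC | intermediate
8 | methyl (3S,4S)-3-(acetyloxy)-4-(methoxymethoxy)-2-methylidenehex-5-enoate | C=C[C@H](OCOC)[C@@H](OC(C)=O)C(=C)C(=O)OC | intermediate
9 | methyl (3S,4R)-3-(acetyloxy)-4-(methoxymethoxy)-2-methylidene-5-oxopentanoate | O=C[C@H](OCOC)[C@@H](OC(C)=O)C(=C)C(=O)OC | intermediate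
10 | methyl (3S,4S,5S)-3-(acetyloxy)-5-hydroxy-4-(methoxymethoxy)-2-methylidene-7-(trimethylsilyl)hept-6-ynoate | C[Si](C)(C)C#C[C@H](O)[C@H](OCOC)[C@@H](OC(C)=O)C(=C)C(=O)OC | intermediate
11 | methyl (3S,4R,5S)-3-(acetyloxy)-5-[(methanesulfonyl)oxy]-4-(methoxymethoxy)-2-methylidene-7-(trimethylsilyl)hept-6-ynoate | C[Si](C)(C)C#C[C@H](OS(C)(=O)=O)[C@H](OCOC)[C@@H](OC(C)=O)C(=C)C(=O)OC | intermediate
12 | but-2-yne-1,4-diol | OCC#CCO | starting material
13 | 4-[(tert-butyldiphenylsilyl)oxy]but-2-yn-1-ol | OCC#CCO[Si](c1ccccc1)(c1ccccc1)C(C)(C)C | intermediate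
14 | sodium 3-{[(tert-butyldiphenylsilyl)oxy]methyl}-2,2-bis(2-methoxyethoxy)-2,5-dihydro-1,2-oxaluminol-2-uide (cyclic alkenylalanate, aluminium cis to the ring CH2O) | [Na+].COCCO[Al-]1(OCCOC)OCC=C1CO[Si](c1ccccc1)(c1ccccc1)C(C)(C)C | intermediate
15 | (2Z)-4-[(tert-butyldiphenylsilyl)oxy]-3-iodobut-2-en-1-ol | OC/C=C(\I)CO[Si](c1ccccc1)(c1ccccc1)C(C)(C)C | intermediate
16 | (2E)-3-{[(tert-butyldiphenylsilyl)oxy]methyl}hepta-2,6-dien-1-ol | OC/C=C(/CO[Si](c1ccccc1)(c1ccccc1)C(C)(C)C)CCC=C | intermediate
17 | (2E)-3-{[(tert-butyldiphenylsilyl)oxy]methyl}hepta-2,6-dienal | O=C/C=C(/CO[Si](c1ccccc1)(c1ccccc1)C(C)(C)C)CCC=C | intermediate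
18 | ethyl[(4S,5S)-5-(acetyloxy)-6-(methoxycarbonyl)-4-(methoxymethoxy)-1-(trimethylsilyl)hepta-1,2,6-trien-1-yl]zinc (allene axis as formed by anti displacement of the mesylate, zinc on the face opposite to the departed oxygen) | CC[Zn]C([Si](C)(C)C)=C=C[C@H](OCOC)[C@@H](OC(C)=O)C(=C)C(=O)OC | intermediate
19 | methyl (3S,4S,5S,6R,7E)-3-(acetyloxy)-8-{[(tert-butyldiphenylsilyl)oxy]methyl}-6-hydroxy-4-(methoxymethoxy)-2-methylidene-5-[(trimethylsilyl)ethynyl]dodeca-7,11-dienoate | C=C(C(=O)OC)[C@H](OC(C)=O)[C@@H](OCOC)[C@@H](C#C[Si](C)(C)C)[C@H](O)/C=C(/CO[Si](c1ccccc1)(c1ccccc1)C(C)(C)C)CCC=C | intermediate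
20 | methyl (1E,5E,7R,8S,9S,10S)-10-(acetyloxy)-5-{[(tert-butyldiphenylsilyl)oxy]methyl}-7-hydroxy-9-(methoxymethoxy)-8-[(trimethylsilyl)ethynyl]cyclodeca-1,5-diene-1-carboxylate | O[C@@H]1/C=C(/CO[Si](c2ccccc2)(c2ccccc2)C(C)(C)C)CC/C=C(/C(=O)OC)[C@H](OC(C)=O)[C@@H](OCOC)[C@H]1C#C[Si](C)(C)C | intermediate
21 | methyl (1E,5E,7R,8S,9S,10S)-10-(acetyloxy)-5-{[(tert-butyldiphenylsilyl)oxy]methyl}-8-ethynyl-7-hydroxy-9-(methoxymethoxy)cyclodeca-1,5-diene-1-carboxylate | O[C@@H]1/C=C(/CO[Si](c2ccccc2)(c2ccccc2)C(C)(C)C)CC/C=C(/C(=O)OC)[C@H](OC(C)=O)[C@@H](OCOC)[C@H]1C#C | intermediate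
22 | methyl (1E,5E,7R,8S,9S,10S)-10-(acetyloxy)-5-{[(tert-butyldiphenylsilyl)oxy]methyl}-8-ethynyl-9-(methoxymethoxy)-7-{[(phenylselanyl)carbonyl]oxy}cyclodeca-1,5-diene-1-carboxylate | O=C([Se]c3ccccc3)O[C@@H]1/C=C(/CO[Si](c2ccccc2)(c2ccccc2)C(C)(C)C)CC/C=C(/C(=O)OC)[C@H](OC(C)=O)[C@@H](OCOC)[C@H]1C#C | intermediate
23 | methyl (3aS,4S,5S,6E,10E,11aR)-5-(acetyloxy)-10-{[(tert-butyldiphenylsilyl)oxy]methyl}-4-(methoxymethoxy)-3-methylidene-2-oxo-2,3,3a,4,5,8,9,11a-octahydrocyclodeca[b]furan-6-carboxylate | C=C1C(=O)O[C@@H]2/C=C(/CO[Si](c3ccccc3)(c3ccccc3)C(C)(C)C)CC/C=C(/C(=O)OC)[C@H](OC(C)=O)[C@@H](OCOC)[C@@H]12 | intermediate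
24 | methyl (3aR,4S,5S,6E,10E,11aR)-5-(acetyloxy)-10-{[(tert-butyldiphenylsilyl)oxy]methyl}-4-hydroxy-3-methylidene-2-oxo-2,3,3a,4,5,8,9,11a-octahydrocyclodeca[b]furan-6-carboxylate | C=C1C(=O)O[C@@H]2/C=C(/CO[Si](c3ccccc3)(c3ccccc3)C(C)(C)C)CC/C=C(/C(=O)OC)[C@H](OC(C)=O)[C@@H](O)[C@@H]12 | intermediate
25 | methyl (3aS,4S,5S,6E,10E,11aR)-5-(acetyloxy)-10-{[(tert-butyldiphenylsilyl)oxy]methyl}-3-methylidene-4-[(2-methylpropanoyl)oxy]-2-oxo-2,3,3a,4,5,8,9,11a-octahydrocyclodeca[b]furan-6-carboxylate | C=C1C(=O)O[C@@H]2/C=C(/CO[Si](c3ccccc3)(c3ccccc3)C(C)(C)C)CC/C=C(/C(=O)OC)[C@H](OC(C)=O)[C@@H](OC(=O)C(C)C)[C@@H]12 | intermediate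
26 | methyl (3aS,4S,5S,6E,10E,11aR)-5-(acetyloxy)-10-(hydroxymethyl)-3-methylidene-4-[(2-methylpropanoyl)oxy]-2-oxo-2,3,3a,4,5,8,9,11a-octahydrocyclodeca[b]furan-6-carboxylate | C=C1C(=O)O[C@@H]2/C=C(/CO)CC/C=C(/C(=O)OC)[C@H](OC(C)=O)[C@@H](OC(=O)C(C)C)[C@@H]12 | target

Total step count: 19. Longest linear sequence: 15 steps (steps 1–7, then 12–19); the dienal 17 is made in a four-step branch (steps 8–11).

Steps most likely to fail

Step 13 is the most exposed. The 1,1-disubstituted, electron-poor acrylate may engage the ruthenium carbene too slowly, so that intermolecular metathesis of the terminal alkene (dimers and oligomers) or double-bond migration takes over from ring closure. The fallback changes the order in which the ring bonds are made and sets out from 10 and 17. Cross-metathesis of the acrylate of 10 with the terminal alkene of 17 (second-generation Hoveyda–Grubbs catalyst, excess 17, CH2Cl2, 40 °C) should form C1=C10 between the two fragments and give methyl (2E,6E)-2-[(1S,2S,3S)-1-(acetyloxy)-3-hydroxy-2-(methoxymethoxy)-5-(trimethylsilyl)pent-4-yn-1-yl]-6-{[(tert-butyldiphenylsilyl)oxy]methyl}-8-oxoocta-2,6-dienoate F1. Mesylation (MsCl, Et3N, CH2Cl2, −78 °C) should give methyl (2E,6E)-2-[(1S,2R,3S)-1-(acetyloxy)-3-[(methanesulfonyl)oxy]-2-(methoxymethoxy)-5-(trimethylsilyl)pent-4-yn-1-yl]-6-{[(tert-butyldiphenylsilyl)oxy]methyl}-8-oxoocta-2,6-dienoate F2. The ring is then closed at C6–C7 by the intramolecular form of the allenylzinc addition (Pd(OAc)2, PPh3, Et2Zn, THF, high dilution, −20 °C), which comes back to the route at 20.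

Step 12 may fail through competing ionisation of the allylic acetate at C9 by zerovalent palladium, through 1,4-elimination of the C8 alkoxide from the allenylzinc, or through eroded anti selectivity with the conjugated aldehyde. The fallback sets out from 11 and avoids both palladium and zinc. Copper-catalysed SN2′ silylation (HSiCl3, CuCl, iPr2NEt, Et2O/MeCN) should give trichloro[(4S,5S)-5-(acetyloxy)-6-(methoxycarbonyl)-4-(methoxymethoxy)-1-(trimethylsilyl)hepta-1,2,6-trien-1-yl]silane F3 with the same anti displacement. Its addition to 17 in DMF through a closed hexacoordinate silicate transition state should deliver the same anti adduct and comes back to the route at 19.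

Step 16 may fail through loss of CO2 from the allylic alkoxycarbonyl radical before it cyclises (leading to deoxygenation at C6), through premature hydrogen transfer to give the formate, or through hydrostannylation of the alkyne. The fallback sets out from 21 and replaces the radical chain by a palladium-catalysed cyclocarbonylation of the homopropargylic alcohol (PdCl2, SnCl2, PPh3, CO, MeCN, 75 °C). An alkoxycarbonyl complex of divalent palladium formed on O6 inserts the alkyne intramolecularly and protonolysis gives the α-methylene lactone, so the sequence comes back to the route at 23 without any new isolated compound.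

Further compounds
F1 | step 13 | methyl (2E,6E)-2-[(1S,2S,3S)-1-(acetyloxy)-3-hydroxy-2-(methoxymethoxy)-5-(trimethylsilyl)pent-4-yn-1-yl]-6-{[(tert-butyldiphenylsilyl)oxy]methyl}-8-oxoocta-2,6-dienoate | C[Si](C)(C)C#C[C@H](O)[C@H](OCOC)[C@@H](OC(C)=O)/C(C(=O)OC)=C\CC/C(CO[Si](c1ccccc1)(c1ccccc1)C(C)(C)C)=C\C=O
F2 | step 13 | methyl (2E,6E)-2-[(1S,2R,3S)-1-(acetyloxy)-3-[(methanesulfonyl)oxy]-2-(methoxymethoxy)-5-(trimethylsilyl)pent-4-yn-1-yl]-6-{[(tert-butyldiphenylsilyl)oxy]methyl}-8-oxoocta-2,6-dienoate | C[Si](C)(C)C#C[C@H](OS(C)(=O)=O)[C@H](OCOC)[C@@H](OC(C)=O)/C(C(=O)OC)=C\CC/C(CO[Si](c1ccccc1)(c1ccccc1)C(C)(C)C)=C\C=O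
F3 | step 12 | trichloro[(4S,5S)-5-(acetyloxy)-6-(methoxycarbonyl)-4-(methoxymethoxy)-1-(trimethylsilyl)hepta-1,2,6-trien-1-yl]silane | Cl[Si](Cl)(Cl)C([Si](C)(C)C)=C=C[C@H](OCOC)[C@@H](OC(C)=O)C(=C)C(=O)OC
F0 | step 16 | none | none
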